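**Plan**
- Retrosynthesis: cut O1–C2 of ring C (Mitsunobu etherification), then C4–C4a (Heck arylation) and C2–C3 (vinyl addition), which leads back to a fully substituted ring B aldehyde. In that aldehyde the aryl–prenyl bond, the aryl–CH= bond and the O–CMe2 bond of the pyran are cut together, giving a bis-ether of 3,4-dihydroxybenzaldehyde.
- Enabling feature: in ring B the free hydroxyl oxygen (on C3') has the prenyl-bearing C2' as its only open ortho carbon, and the pyran oxygen (on C4') has C5' as its only open ortho carbon. A 1,1-dimethylallyl ether on the first oxygen and a 1,1-dimethylpropargyl ether on the second can therefore rearrange only to the positions the target needs.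
- Forward: two O-alkylations; one heating that installs the prenyl group and closes the dimethylpyran ring; C2–C3 and C4–C4a bond formation to a 1,3-diarylpropan-1-one; ring C closed last.
- Stereochemistry: the single stereocentre comes from a CBS reduction to the (S)-carbinol, which is inverted in the Mitsunobu ring closure to give (2R).

Key step: step 4

Assumption: the stereocentre of the target SMILES is read as (2R) (O1 > ring B carbon > C3 > H); 3-chloro-3-methylbut-1-yne, vinylmagnesium bromide, the silyl chlorides and the CBS catalyst are purchased.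

**Route**

Step 1
Reactants: 1 3,4-dihydroxybenzaldehyde; 2 3-chloro-3-methylbut-1-yne
Product: 3 3-hydroxy-4-(2-methylbut-3-yn-2-yloxy)benzaldehyde
Conditions: K2CO3 (1.1 equiv), KI, CuI (cat.), DMF, 55 °C
Reagents that add atoms: none
Why: Copper-assisted Williamson-type propargylic etherification, in which the hydroxyl para to the formyl group is much the more acidic, so one equivalent of carbonate should generate only the 4-phenoxide and leave O3 free.

Step 2
Reactants: 4 2-methylbut-3-en-2-ol
Product: 6 methyl 2-methylbut-3-en-2-yl carbonate, via lithium 2-methylbut-3-en-2-olate 5 (not isolated)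
Conditions: n-BuLi, THF, −78 °C; then ClCO2Me, −78 °C to rt
Reagents that add atoms: methyl chloroformate, COC(=O)Cl
Why: Acylation of a preformed lithium tert-alkoxide with a chloroformate is the standard access to tertiary allylic carbonates and avoids acid that would ionise the allylic alcohol.

Step 3
Reactants: 3 3-hydroxy-4-(2-methylbut-3-yn-2-yloxy)benzaldehyde; 6 methyl 2-methylbut-3-en-2-yl carbonate
Product: 7 3-(2-methylbut-3-en-2-yloxy)-4-(2-methylbut-3-yn-2-yloxy)benzaldehyde
Conditions: Pd(PPh3)4 (3 mol%), THF, 4 Å MS, 0 °C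
Reagents that add atoms: none
Why: Tsuji–Trost O-allylation, in which zerovalent palladium ionises the carbonate to the 1,1-dimethyl-π-allyl complex with loss of CO2, the released methoxide deprotonates the phenol, and at 0 °C the phenoxide should attack the more substituted allyl terminus under kinetic control to give the tertiary ether, the terminal alkyne being inert without copper.

Step 4
Reactants: 7 3-(2-methylbut-3-en-2-yloxy)-4-(2-methylbut-3-yn-2-yloxy)benzaldehyde
Product: 11 8-hydroxy-2,2-dimethyl-7-(3-methylbut-2-enyl)-2H-chromene-6-carbaldehyde, via prenylphenol propargyl ether 8 (not isolated), via allenyl catechol 9 (not isolated), via ortho-quinone methide 10 (not isolated)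
Conditions: PhNEt2 (degassed), 130 °C then 190 °C, sealed tube
Reagents that add atoms: none
Why: The 1,1-dimethylallyl ether on O3 undergoes an aromatic Claisen [3,3] shift to C2 and the dienone tautomerises to prenylphenol 8, after which the 1,1-dimethylpropargyl ether on O4 shifts [3,3] to C5, the allenyl dienone enolises to 9 and a [1,5]-hydrogen shift from the phenol to the central allene carbon gives ortho-quinone methide 10. The pyran ring closes from 10 by a thermal oxa-6π electrocyclisation of its 1-oxatriene unit, which forms the O–CMe2 bond and restores the aromatic ring. The closest known reactions are the thermal rearrangement of aryl 1,1-dimethylallyl ethers to ortho-prenylphenols and the propargyl Claisen–electrocyclisation of aryl 1,1-dimethylpropargyl ethers to 2,2-dimethyl-2H-chromenes, run here in one flask. No stereocentre is formed. The step needs complete regiocontrol of both C–C bond formations, and the substrate gives it because the second ortho carbon of each ether oxygen is the carbon that carries the other oxygen, while fast tautomerisation at the CH positions C2 and C5 prevents onward migration. The weakly basic amine solvent suppresses acid-catalysed ionisation of the tertiary ethers and cyclisation of the prenylphenol onto its side chain.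

Step 5
Reactants: 11 8-hydroxy-2,2-dimethyl-7-(3-methylbut-2-enyl)-2H-chromene-6-carbaldehyde
Product: 12 8-(tert-butyldimethylsilyloxy)-2,2-dimethyl-7-(3-methylbut-2-enyl)-2H-chromene-6-carbaldehyde
Conditions: TBSCl, imidazole, DMF, rt
Reagents that add atoms: tert-butyldimethylsilyl chloride, CC(C)(C)[Si](C)(C)Cl
Why: Imidazole-promoted silylation of a phenol masks the acidic ring B hydroxyl before the Grignard, Heck and borane steps.

Step 6
Reactants: 12 8-(tert-butyldimethylsilyloxy)-2,2-dimethyl-7-(3-methylbut-2-enyl)-2H-chromene-6-carbaldehyde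
Product: 13 rac-1-[8-(tert-butyldimethylsilyloxy)-2,2-dimethyl-7-(3-methylbut-2-enyl)-2H-chromen-6-yl]prop-2-en-1-ol
Conditions: vinylmagnesium bromide, THF, −78 to 0 °C; aq NH4Cl
Reagents that add atoms: vinylmagnesium bromide, C=C[Mg]Br
Why: Grignard 1,2-addition to an aromatic aldehyde gives the secondary allylic alcohol as a racemate, which is acceptable because this carbon becomes a carbonyl group in step 8.

Step 7
Reactants: 14 4-iodobenzene-1,3-diol (4-iodoresorcinol)
Product: 15 1-iodo-2,4-bis(triisopropylsilyloxy)benzene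
Conditions: TIPSCl (2.5 equiv), imidazole, DMF, rt to 40 °C
Reagents that add atoms: triisopropylsilyl chloride, CC(C)[Si](Cl)(C(C)C)C(C)C
Why: Imidazole-promoted silylation of both phenols gives a base-stable aryl iodide whose oxygen ortho to iodine later becomes O1 of ring C and whose oxygen para to iodine becomes the 7-hydroxyl.

Step 8
Reactants: 13 rac-1-[8-(tert-butyldimethylsilyloxy)-2,2-dimethyl-7-(3-methylbut-2-enyl)-2H-chromen-6-yl]prop-2-en-1-ol; 15 1-iodo-2,4-bis(triisopropylsilyloxy)benzene
Product: 17 3-[2,4-bis(triisopropylsilyloxy)phenyl]-1-[8-(tert-butyldimethylsilyloxy)-2,2-dimethyl-7-(3-methylbut-2-enyl)-2H-chromen-6-yl]propan-1-one, via enol 16 (not isolated)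
Conditions: Pd(OAc)2 (5 mol%), Bu4NCl, NaHCO3, DMF, 50 °C
Reagents that add atoms: none
Why: Heck arylation of a secondary allylic alcohol under phosphine-free phase-transfer conditions, in which the aryl group adds to the terminal alkene carbon, β-hydride elimination towards the carbinol gives enol 16 and tautomerisation gives the saturated aryl ketone, the monosubstituted vinyl group inserting far faster than the trisubstituted prenyl and the cyclic chromene double bonds.

Step 9
Reactants: 17 3-[2,4-bis(triisopropylsilyloxy)phenyl]-1-[8-(tert-butyldimethylsilyloxy)-2,2-dimethyl-7-(3-methylbut-2-enyl)-2H-chromen-6-yl]propan-1-one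
Product: 18 (1S)-3-[2,4-bis(triisopropylsilyloxy)phenyl]-1-[8-(tert-butyldimethylsilyloxy)-2,2-dimethyl-7-(3-methylbut-2-enyl)-2H-chromen-6-yl]propan-1-ol
Conditions: (R)-2-methyl-CBS-oxazaborolidine (20 mol%), catecholborane, toluene, −78 to −40 °C; MeOH, then H2O
Reagents that add atoms: none
Why: Corey–Bakshi–Shibata reduction, in which the (R)-oxazaborolidine treats the ortho-substituted ring B aryl group as the large substituent and should deliver hydride to the face that gives the (S)-carbinol (the sense established for aryl alkyl ketones), with catecholborane chosen because it does not hydroborate the prenyl or chromene double bonds at low temperature.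

Step 10
Reactants: 18 (1S)-3-[2,4-bis(triisopropylsilyloxy)phenyl]-1-[8-(tert-butyldimethylsilyloxy)-2,2-dimethyl-7-(3-methylbut-2-enyl)-2H-chromen-6-yl]propan-1-ol
Product: 19 4-[(3S)-3-hydroxy-3-[8-hydroxy-2,2-dimethyl-7-(3-methylbut-2-enyl)-2H-chromen-6-yl]propyl]benzene-1,3-diol
Conditions: TBAF (3.5 equiv), AcOH, THF, 0 °C
Reagents that add atoms: none
Why: Fluoride-mediated cleavage of the three aryl silyl ethers, buffered with acetic acid so that the prenylphenol and the chromene see neither strong base nor acid, leaves the stereocentre untouched.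

Step 11
Reactants: 19 4-[(3S)-3-hydroxy-3-[8-hydroxy-2,2-dimethyl-7-(3-methylbut-2-enyl)-2H-chromen-6-yl]propyl]benzene-1,3-diol
Product: 20 (2R)-2-[8-hydroxy-2,2-dimethyl-7-(3-methylbut-2-enyl)-2H-chromen-6-yl]-3,4-dihydro-2H-chromen-7-ol (CNP0175270.2)
Conditions: PPh3, DIAD, THF (0.02 M), 0 °C to rt
Reagents that add atoms: none
Why: Intramolecular Mitsunobu etherification, in which only the ring A hydroxyl ortho to the propyl chain can reach the activated carbinol through a six-membered transition state, and SN2 displacement of the oxyphosphonium with inversion should turn the (S)-carbinol into the (2R)-configured C2 of ring C.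

**Compound list**

1 | 3,4-dihydroxybenzaldehyde | O=Cc1ccc(O)c(O)c1 | starting material
2 | 3-chloro-3-methylbut-1-yne | CC(C)(Cl)C#C | starting material
3 | 3-hydroxy-4-(2-methylbut-3-yn-2-yloxy)benzaldehyde | O=Cc1ccc(OC(C)(C)C#C)c(O)c1 | intermediate
4 | 2-methylbut-3-en-2-ol | CC(C)(O)C=C | starting material
5 | lithium 2-methylbut-3-en-2-olate | [Li+].CC(C)([O-])C=C | intermediate
6 | methyl 2-methylbut-3-en-2-yl carbonate | COC(=O)OC(C)(C)C=C | intermediate
7 | 3-(2-methylbut-3-en-2-yloxy)-4-(2-methylbut-3-yn-2-yloxy)benzaldehyde | O=Cc1ccc(OC(C)(C)C#C)c(OC(C)(C)C=C)c1 | intermediate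
8 | 3-hydroxy-4-(2-methylbut-3-yn-2-yloxy)-2-(3-methylbut-2-enyl)benzaldehyde | O=Cc1ccc(OC(C)(C)C#C)c(O)c1CC=C(C)C | intermediate
9 | 3,4-dihydroxy-5-(3-methylbuta-1,2-dienyl)-2-(3-methylbut-2-enyl)benzaldehyde | O=Cc1cc(C=C=C(C)C)c(O)c(O)c1CC=C(C)C | intermediate
10 | 5-hydroxy-3-(3-methylbut-2-enylidene)-6-(3-methylbut-2-enyl)-4-oxocyclohexa-1,5-diene-1-carbaldehyde (ortho-quinone methide) | O=CC1=CC(=CC=C(C)C)C(=O)C(O)=C1CC=C(C)C | intermediate
11 | 8-hydroxy-2,2-dimethyl-7-(3-methylbut-2-enyl)-2H-chromene-6-carbaldehyde | CC(C)=CCc1c(C=O)cc2c(c1O)OC(C)(C)C=C2 | intermediate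
12 | 8-(tert-butyldimethylsilyloxy)-2,2-dimethyl-7-(3-methylbut-2-enyl)-2H-chromene-6-carbaldehyde | CC(C)=CCc1c(C=O)cc2c(c1O[Si](C)(C)C(C)(C)C)OC(C)(C)C=C2 | intermediate
13 | rac-1-[8-(tert-butyldimethylsilyloxy)-2,2-dimethyl-7-(3-methylbut-2-enyl)-2H-chromen-6-yl]prop-2-en-1-ol | CC(C)=CCc1c(C(O)C=C)cc2c(c1O[Si](C)(C)C(C)(C)C)OC(C)(C)C=C2 | intermediate
14 | 4-iodobenzene-1,3-diol | Oc1ccc(I)c(O)c1 | starting material
15 | 1-iodo-2,4-bis(triisopropylsilyloxy)benzene | CC(C)[Si](Oc1ccc(I)c(O[Si](C(C)C)(C(C)C)C(C)C)c1)(C(C)C)C(C)C | intermediate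
16 | 3-[2,4-bis(triisopropylsilyloxy)phenyl]-1-[8-(tert-butyldimethylsilyloxy)-2,2-dimethyl-7-(3-methylbut-2-enyl)-2H-chromen-6-yl]prop-1-en-1-ol (enol) | CC(C)=CCc1c(C(O)=CCc3ccc(O[Si](C(C)C)(C(C)C)C(C)C)cc3O[Si](C(C)C)(C(C)C)C(C)C)cc2c(c1O[Si](C)(C)C(C)(C)C)OC(C)(C)C=C2 | intermediate
17 | 3-[2,4-bis(triisopropylsilyloxy)phenyl]-1-[8-(tert-butyldimethylsilyloxy)-2,2-dimethyl-7-(3-methylbut-2-enyl)-2H-chromen-6-yl]propan-1-one | CC(C)=CCc1c(C(=O)CCc3ccc(O[Si](C(C)C)(C(C)C)C(C)C)cc3O[Si](C(C)C)(C(C)C)C(C)C)cc2c(c1O[Si](C)(C)C(C)(C)C)OC(C)(C)C=C2 | intermediate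
18 | (1S)-3-[2,4-bis(triisopropylsilyloxy)phenyl]-1-[8-(tert-butyldimethylsilyloxy)-2,2-dimethyl-7-(3-methylbut-2-enyl)-2H-chromen-6-yl]propan-1-ol | CC(C)=CCc1c([C@@H](O)CCc3ccc(O[Si](C(C)C)(C(C)C)C(C)C)cc3O[Si](C(C)C)(C(C)C)C(C)C)cc2c(c1O[Si](C)(C)C(C)(C)C)OC(C)(C)C=C2 | intermediate
19 | 4-[(3S)-3-hydroxy-3-[8-hydroxy-2,2-dimethyl-7-(3-methylbut-2-enyl)-2H-chromen-6-yl]propyl]benzene-1,3-diol | CC(C)=CCc1c([C@@H](O)CCc3ccc(O)cc3O)cc2c(c1O)OC(C)(C)C=C2 | intermediate
20 | (2R)-2-[8-hydroxy-2,2-dimethyl-7-(3-methylbut-2-enyl)-2H-chromen-6-yl]-3,4-dihydro-2H-chromen-7-ol | CC(C)=CCc1c([C@H]2CCc3ccc(O)cc3O2)cc2c(c1O)OC(C)(C)C=C2 | target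

**Totals**
Total step count: 11.
Longest linear sequence: 9 steps (steps 1, 3, 4, 5, 6, 8, 9, 10 and 11, from 1).

**Steps most likely to fail**

1. Step 4. At the temperature the propargyl rearrangement needs, the tertiary allyl ether may fragment with loss of isoprene before it migrates, and the aldehyde may be consumed in an ene-type cyclisation with the newly installed prenyl chain. The fallback separates the two temperature regimes and sets out from 3. Heating 3 alone in PhNEt2 at 190 °C should give 8-hydroxy-2,2-dimethyl-2H-chromene-6-carbaldehyde F1, with no allyl ether or prenyl group present. The phenol of F1 is then tert-prenylated with carbonate 6 and Pd(PPh3)4 in THF at 0 °C to give 2,2-dimethyl-8-(2-methylbut-3-en-2-yloxy)-2H-chromene-6-carbaldehyde F2. This single ether is rearranged in toluene at about 120 °C, where O8 has only C7 as open ortho carbon, and the route is rejoined at 11.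

2. Step 11. The activated carbinol is a para-alkoxybenzylic centre, so ionisation may compete with direct displacement and erode the enantiopurity, and the two uninvolved phenols may be alkylated intermolecularly. The fallback never breaks the carbinol C–O bond and keeps the other phenols silylated; it sets out from 13.
   - Commercial 3-bromo-4-iodophenol F3 is silylated (TIPSCl, imidazole, DMF) to (3-bromo-4-iodophenoxy)triisopropylsilane F4.
   - Heck arylation of 13 at the C–I bond of F4 under the conditions of step 8 should give 3-[2-bromo-4-(triisopropylsilyloxy)phenyl]-1-[8-(tert-butyldimethylsilyloxy)-2,2-dimethyl-7-(3-methylbut-2-enyl)-2H-chromen-6-yl]propan-1-one F5.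
   - Reduction with (S)-2-methyl-CBS-oxazaborolidine and catecholborane gives (1R)-3-[2-bromo-4-(triisopropylsilyloxy)phenyl]-1-[8-(tert-butyldimethylsilyloxy)-2,2-dimethyl-7-(3-methylbut-2-enyl)-2H-chromen-6-yl]propan-1-ol F6.
   - Intramolecular Buchwald-type C–O coupling (Pd(OAc)2, 2-(di-tert-butylphosphino)-1,1'-binaphthyl, Cs2CO3, toluene, 70 °C) closes ring C with retention to give (2R)-2-[8-(tert-butyldimethylsilyloxy)-2,2-dimethyl-7-(3-methylbut-2-enyl)-2H-chromen-6-yl]-7-(triisopropylsilyloxy)-3,4-dihydro-2H-chromene F7.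
   - TBAF/AcOH in THF then gives 20.

3. Step 8. β-Hydride elimination may go away from the carbinol and give the arylated allylic alcohol instead of the ketone, the allylic alcohol may isomerise to the ethyl ketone before arylation, or insertion may be slowed by the ortho-silyloxy group of the iodide. The fallback joins the same two carbons by a B-alkyl Suzuki–Miyaura coupling and sets out from 13. Treatment with 9-BBN (2.2 equiv, THF, rt) should silylate nothing, borylate the hydroxyl and hydroborate only the terminal alkene, giving 9-[1-[8-(tert-butyldimethylsilyloxy)-2,2-dimethyl-7-(3-methylbut-2-enyl)-2H-chromen-6-yl]-3-(9-borabicyclo[3.3.1]nonan-9-yl)propoxy]-9-borabicyclo[3.3.1]nonane F8. Coupling of F8 with 15 (PdCl2(dppf), aq K3PO4, THF/DMF, 50 °C) gives rac-3-[2,4-bis(triisopropylsilyloxy)phenyl]-1-[8-(tert-butyldimethylsilyloxy)-2,2-dimethyl-7-(3-methylbut-2-enyl)-2H-chromen-6-yl]propan-1-ol F9. Dess–Martin periodinane with NaHCO3 in CH2Cl2 oxidises F9 to 17, where the route is rejoined.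

Further compounds
F1 | step 4 | 8-hydroxy-2,2-dimethyl-2H-chromene-6-carbaldehyde | O=Cc1cc(O)c2c(c1)C=CC(C)(C)O2
F2 | step 4 | 2,2-dimethyl-8-(2-methylbut-3-en-2-yloxy)-2H-chromene-6-carbaldehyde | O=Cc1cc(OC(C)(C)C=C)c2c(c1)C=CC(C)(C)O2
F3 | step 11 | 3-bromo-4-iodophenol (purchased) | Oc1ccc(I)c(Br)c1
F4 | step 11 | (3-bromo-4-iodophenoxy)triisopropylsilane | CC(C)[Si](Oc1ccc(I)c(Br)c1)(C(C)C)C(C)C
F5 | step 11 | 3-[2-bromo-4-(triisopropylsilyloxy)phenyl]-1-[8-(tert-butyldimethylsilyloxy)-2,2-dimethyl-7-(3-methylbut-2-enyl)-2H-chromen-6-yl]propan-1-one | CC(C)=CCc1c(C(=O)CCc3ccc(O[Si](C(C)C)(C(C)C)C(C)C)cc3Br)cc2c(c1O[Si](C)(C)C(C)(C)C)OC(C)(C)C=C2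
F6 | step 11 | (1R)-3-[2-bromo-4-(triisopropylsilyloxy)phenyl]-1-[8-(tert-butyldimethylsilyloxy)-2,2-dimethyl-7-(3-methylbut-2-enyl)-2H-chromen-6-yl]propan-1-ol | CC(C)=CCc1c([C@H](O)CCc3ccc(O[Si](C(C)C)(C(C)C)C(C)C)cc3Br)cc2c(c1O[Si](C)(C)C(C)(C)C)OC(C)(C)C=C2
F7 | step 11 | (2R)-2-[8-(tert-butyldimethylsilyloxy)-2,2-dimethyl-7-(3-methylbut-2-enyl)-2H-chromen-6-yl]-7-(triisopropylsilyloxy)-3,4-dihydro-2H-chromene | CC(C)=CCc1c([C@H]2CCc3ccc(O[Si](C(C)C)(C(C)C)C(C)C)cc3O2)cc2c(c1O[Si](C)(C)C(C)(C)C)OC(C)(C)C=C2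
F8 | step 8 | 9-[1-[8-(tert-butyldimethylsilyloxy)-2,2-dimethyl-7-(3-methylbut-2-enyl)-2H-chromen-6-yl]-3-(9-borabicyclo[3.3.1]nonan-9-yl)propoxy]-9-borabicyclo[3.3.1]nonane | CC(C)=CCc1c(C(OB2C3CCCC2CCC3)CCB2C3CCCC2CCC3)cc2c(c1O[Si](C)(C)C(C)(C)C)OC(C)(C)C=C2
F9 | step 8 | rac-3-[2,4-bis(triisopropylsilyloxy)phenyl]-1-[8-(tert-butyldimethylsilyloxy)-2,2-dimethyl-7-(3-methylbut-2-enyl)-2H-chromen-6-yl]propan-1-ol | CC(C)=CCc1c(C(O)CCc3ccc(O[Si](C(C)C)(C(C)C)C(C)C)cc3O[Si](C(C)C)(C(C)C)C(C)C)cc2c(c1O[Si](C)(C)C(C)(C)C)OC(C)(C)C=C2
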